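Remark on the chemistry: atoms carry eremophilane numbers (decalin C1–C10, isopropenyl C11–C13, methyls on C4 and C5), β is the face of the C5 methyl and "trans" means 5β‑CH3/10α‑H. Read this way the target SMILES is 3α‑O, 4β‑CH3, 7α‑isopropenyl, 9α‑O, 10α‑H, that is (3R,4R,5R,7S,9S,10R), with every substituent equatorial except the angular methyl.

## The problem

Compound 30 is a trans‑fused decalin. Ring A (C1–C5, C10) carries the 3α‑tiglate and the cis 4β,5β‑dimethyl pair. Ring B (C5–C10) carries the 7α‑isopropenyl group, the C8 ketone and the 9α‑senecioate. C5 is quaternary and C10 has no carbonyl neighbour, so the ring fusion and its relation to C4 cannot be repaired later and must come out of the ring‑forming event. C3 and C4 form a syn methyl/oxygen pair that an auxiliary aldol can deliver, and these two centres can then steer C5 and C10. C7 and C9 flank the ketone and hold the thermodynamically preferred equatorial groups, so substrate control suffices there, but the same acidity makes them fragile. The delicate functions are the β,γ‑unsaturated isopropenyl ketone (drift to the conjugated isopropylidene isomer, C7 epimerisation), the α‑acyloxy ketone (C9 epimerisation, ketol transposition once the hydroxyl is free) and two different unsaturated esters on two secondary alcohols. The enabling feature lies in ring B: a C8 carbonyl with oxygen on C9 is what a C8=C9 enol silane gives on oxidation, and that enol silane is the cyclohexene of a [4+2] union of a C7=C8(OSi)–C9=C10 diene with a C5=C6 dienophile. C6 is a bare CH2 beside quaternary C5, so a formyl group can sit there to activate the dienophile and be excised afterwards.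

## Retrosynthesis

**Ester C–O bonds at C9 and C3 (30 ⇒ 28 + 29; 27 ⇒ 25 + 26; back to 24).** Neither unsaturated ester would survive enolate chemistry at C7, hydride reduction or the rhodium step, so both go on at the end. The α‑acyloxy ketone is the most base‑sensitive unit, so the senecioate is last. The two hydroxyls must be distinguishable: C3 is carried as a triethylsilyl ether from the first steps and C9 as the tert‑butyldimethylsilyl ether that the enol silane leaves behind. The precursor 24 then needs only two non‑basic desilylations and two acylations that leave the C11 double bond in place.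

**C7–C11 (24 ⇒ 22 ⇒ 18 + acetone 19).** The isopropenyl group is cut back to an acetone aldol adduct. Carrying these three carbons on the diene terminus through the cycloaddition was considered and set aside: it would crowd the forming C6–C7 bond and put a second diene into the substrate. The decalone 18 is simpler by one stereocentre and one alkene. The forward reaction must enolise at C7 and not C9, bring acetone in from the α face, and eliminate toward a methyl group and not toward the ring.

**C6–CHO and C9–O (18 ⇒ 17 ⇒ 15).** Adding a formyl group back onto C6 and removing the C9 oxygen reveals the enol silane 15. Since C6 is CH2 in the target, any activator there must be traceless; formyl is the smallest strong acceptor and leaves as CO under neutral conditions. Because the double bond of 15 is C8=C9, C9 is oxidised without any choice between C7 and C9.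

**C5–C10 and C6–C7 (15 ⇒ 14, key step).** Both rings are opened at once to the acyclic trienal 14. Against a stepwise annulation this cut removes both rings and three stereocentres (C5, C6, C10) in one operation and leaves only the C3/C4 pair. The forward reaction must give the trans fusion and choose the diene face dictated by C3 and C4. One limit is accepted knowingly: the tether places silyloxy and formyl 1,3 to each other in the product, which is not the orientation that the polarised partners would choose on their own. The silyloxy group therefore earns its place through the regiodefined enol silane and a raised diene HOMO, not through charge matching, and the cyclisation is planned under neutral thermal conditions.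

**Oxidation level and enol silane (14 ⇒ 13 ⇒ 12 ⇒ 11).** The enal is unmasked last because it is the trigger. The enol silane is made while C6 still carries an ester, since soft enolisation distinguishes a methyl ketone from an enoate but would turn an enal into its own dienol silane.

**C9=C10 (11 ⇒ 9 + methyl vinyl ketone 10).** Cross‑metathesis adds C7–C9 to a terminal alkene. It is preferred to carrying an enone from the start, which would not survive the Grignard and olefination steps.

**C5=C6 (9 ⇒ 7 + triethyl phosphonoacetate 8).** Olefination of a methyl ketone supplies the β‑methyl enoate. The E geometry is needed, since it places the formyl group cis to the C5 methyl and trans to the tether.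

**C3–C4 (7 ⇒ 6 ⇒ 5 ⇒ 4 ⇒ 1 + 4‑pentenal 2).** A syn aldol of propionimide 1 sets both tether stereocentres in one step, and the terminal alkene of 2 is the handle for the diene.

## Roads not taken

**Alternative 1: dearomatisation, bicyclooctenol, anionic oxy‑Cope.** The cut is C5–C6 with a temporary C3–C8 bond. A masked o‑quinone from a dimethylguaiacol would be bridged by a two‑carbon dienophile and vinylated to the carbinol A2. Its potassium alkoxide (KH, 18‑crown‑6) would rearrange to the octalone A1. Merits: the quaternary C5 forms in a reliable sigmatropic shift, and C8 and C9 arrive fully differentiated as ketone and ketal, a cleaner oxidation pattern than in the chosen plan. Weak points: A1 is cis‑fused and the target is trans, so C10 would have to be inverted through a C9 carbonyl with no clear thermodynamic bias beside an angular methyl. The sequence is racemic unless an asymmetric cycloaddition or a resolution is added. C3 and C4 would have to be set late by hydroboration of a C3=C4 alkene on a cis‑decalin, and the isopropenyl group still needs the same aldol and dehydration. The chosen plan also fixes the C8/C9 pattern, through the enol silane, and adds control of the fusion and of absolute configuration.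

**Alternative 2: carbonyl‑ene closure of ring B.** The cut is C7–C8. ZnBr2 would activate the aldehyde of the seco compound A4; the prenyl carbon C7 bonds to C8 while a C12 hydrogen passes to oxygen, giving A3. Merit: in one respect this is better than the chosen plan. The isopropenyl group and the equatorial C7 centre are created in the ring closure through an all‑equatorial chair, with no dehydration whose direction must be controlled. Weak points: A3 has no oxygen on C9. After oxidation to the ketone, C9 would have to be hydroxylated in the presence of a C7 hydrogen that is both α to the carbonyl and allylic. In addition A4 already contains C3, C4, quaternary C5 and C10 on a cyclohexane, so the hardest stereochemical problem is moved into the precursor. Against the cleaner isopropenyl installation, the chosen plan sets a regiodefined C9 oxidation and the formation of ring A with its quaternary centre in the same step as ring B.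

**Alternative 3: glyoxal‑initiated cationic bicyclisation.** The cuts are C9–C10 and C4–C5. Cu(OTf)2 with a chiral bis(oxazoline) would chelate the ketoaldehyde of A6; C10 attacks C9 and the enol silane carbon C4 captures the C5 cation, giving A5. Merits: this is the shortest route on paper and is catalytic in the chiral source. Both rings, four stereocentres and both carbonyls form together, which is better step economy than the chosen plan. Weak points: A6 holds an α‑ketoaldehyde and a nucleophilic enol silane in one molecule, so direct Mukaiyama addition competes with the alkene‑initiated cascade. The C9 configuration depends on the chelate geometry in a cascade that has little precedent with this terminator. A5 then needs the C3 ketone reduced in the presence of the C8 ketone and a free ketol. The chosen plan is longer; it sets against this that every step belongs to an established reaction class and that the C3 and C9 oxygens are differentiated from the outset.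

Key step: step 10

## Route

Step 1
Reactants: 1 (S)-4-benzyl-3-propionyloxazolidin-2-one; 2 4-pentenal
Product: 4 (S)-4-benzyl-3-[(2S,3R)-3-hydroxy-2-methylhept-6-enoyl]oxazolidin-2-one, via Z-dibutylboron enolate 3 (not isolated)
Conditions: Bu2BOTf, i-Pr2NEt, CH2Cl2, −78 → 0 °C; 2, −78 → 0 °C; H2O2, MeOH, pH 7 buffer
Reagents that add atoms: none
Why: Evans syn aldol; the Z-boron enolate 3 reacts through a closed chair transition state on the face away from the benzyl group, which sets C4 (S) and C3 (R), the future 4β-methyl and 3α-oxygen.

Step 2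
Reactants: 4 (S)-4-benzyl-3-[(2S,3R)-3-hydroxy-2-methylhept-6-enoyl]oxazolidin-2-one
Product: 5 (2S,3R)-3-hydroxy-N-methoxy-N,2-dimethylhept-6-enamide
Conditions: MeNH(OMe)·HCl, AlMe3, CH2Cl2, −20 → 0 °C
Reagents that add atoms: N,O-dimethylhydroxylamine hydrochloride, CNOC.Cl
Why: Aluminium amide transamidation to the Weinreb amide; the free β-hydroxyl assists exocyclic cleavage, the auxiliary is recovered and no stereocentre is touched.

Step 3
Reactants: 5 (2S,3R)-3-hydroxy-N-methoxy-N,2-dimethylhept-6-enamide
Product: 6 (2S,3R)-N-methoxy-N,2-dimethyl-3-(triethylsilyloxy)hept-6-enamide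
Conditions: Et3SiCl, imidazole, DMF, 0 °C → rt
Reagents that add atoms: chlorotriethylsilane, CC[Si](Cl)(CC)CC
Why: Standard silylation of a secondary alcohol; the triethylsilyl group is chosen so that C3 can later be unmasked before the tert-butyldimethylsilyl ether on C9.

Step 4
Reactants: 6 (2S,3R)-N-methoxy-N,2-dimethyl-3-(triethylsilyloxy)hept-6-enamide
Product: 7 (3S,4R)-3-methyl-4-(triethylsilyloxy)oct-7-en-2-one
Conditions: MeMgBr, THF, 0 °C; aq. NH4Cl
Reagents that add atoms: methylmagnesium bromide, C[Mg]Br
Why: Grignard addition to a Weinreb amide stops at the ketone through the chelated tetrahedral intermediate, and the α-stereocentre is not enolised under these conditions.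

Step 5
Reactants: 7 (3S,4R)-3-methyl-4-(triethylsilyloxy)oct-7-en-2-one; 8 triethyl phosphonoacetate
Product: 9 ethyl (2E,4R,5R)-3,4-dimethyl-5-(triethylsilyloxy)nona-2,8-dienoate
Conditions: NaH, THF, 0 → 50 °C
Reagents that add atoms: none
Why: Horner–Wadsworth–Emmons olefination of a methyl ketone places the ester trans to the branched C4 substituent (E); the minor Z isomer is removed by chromatography because only the E-enal leads to the trans ring fusion.

Step 6
Reactants: 9 ethyl (2E,4R,5R)-3,4-dimethyl-5-(triethylsilyloxy)nona-2,8-dienoate; 10 methyl vinyl ketone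
Product: 11 ethyl (2E,4R,5R,8E)-3,4-dimethyl-10-oxo-5-(triethylsilyloxy)undeca-2,8-dienoate
Conditions: second-generation Hoveyda–Grubbs catalyst RuCl2(H2IMes)(=CH-C6H4-2-O-i-Pr) (5 mol %), 10 (4 equiv), CH2Cl2, 40 °C
Reagents that add atoms: none
Why: Olefin cross-metathesis of a terminal alkene with an electron-poor partner gives the E-enone, and the trisubstituted enoate is inert to the ruthenium carbene.

Step 7
Reactants: 11 ethyl (2E,4R,5R,8E)-3,4-dimethyl-10-oxo-5-(triethylsilyloxy)undeca-2,8-dienoate
Product: 12 ethyl (2E,4R,5R,8E)-10-(tert-butyldimethylsilyloxy)-3,4-dimethyl-5-(triethylsilyloxy)undeca-2,8,10-trienoate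
Conditions: TBSOTf, Et3N, CH2Cl2, −78 → 0 °C
Reagents that add atoms: tert-butyldimethylsilyl triflate, CC(C)(C)[Si](C)(C)OS(=O)(=O)C(F)(F)F
Why: Soft enolisation of the methyl ketone on its methyl side gives the cross-conjugated 2-silyloxydiene; the enoate is not enolised, which is why an ester and not an aldehyde is present at this stage.

Step 8
Reactants: 12 ethyl (2E,4R,5R,8E)-10-(tert-butyldimethylsilyloxy)-3,4-dimethyl-5-(triethylsilyloxy)undeca-2,8,10-trienoate
Product: 13 (2E,4R,5R,8E)-10-(tert-butyldimethylsilyloxy)-3,4-dimethyl-5-(triethylsilyloxy)undeca-2,8,10-trien-1-ol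
Conditions: i-Bu2AlH, CH2Cl2, −78 °C; aq. KNaC4H4O6
Reagents that add atoms: none
Why: 1,2-Reduction of the enoate by i-Bu2AlH gives the allylic alcohol, and the non-acidic tartrate work-up preserves the enol silane.

Step 9
Reactants: 13 (2E,4R,5R,8E)-10-(tert-butyldimethylsilyloxy)-3,4-dimethyl-5-(triethylsilyloxy)undeca-2,8,10-trien-1-ol
Product: 14 (2E,4R,5R,8E)-10-(tert-butyldimethylsilyloxy)-3,4-dimethyl-5-(triethylsilyloxy)undeca-2,8,10-trienal
Conditions: MnO2, CH2Cl2, 0 °C → rt
Reagents that add atoms: none
Why: Allylic oxidation with MnO2 under neutral conditions gives the E-enal without touching either silyl ether; 14 is filtered and used directly.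

Step 10
Reactants: 14 (2E,4R,5R,8E)-10-(tert-butyldimethylsilyloxy)-3,4-dimethyl-5-(triethylsilyloxy)undeca-2,8,10-trienal
Product: 15 8-(tert-butyldimethylsilyloxy)-6β-formyl-4β,5β-dimethyl-3α-(triethylsilyloxy)-trans-octal-8-ene (10α-H)
Conditions: toluene (0.01 M), BHT (cat.), 140 °C, sealed base-washed vessel
Reagents that add atoms: none
Why: A concerted, asynchronous suprafacial [4+2] cycloaddition joins the s-cis 2-silyloxydiene C7=C8(OSi)–C9=C10 to the E-enal C5=C6 and forms C5–C10 and C6–C7; the closest known reaction type is the thermal type 1 intramolecular Diels–Alder reaction of 1,7,9-decatrienes with a terminal E-acceptor, including cases that create an angular methyl. Ring B is the cyclohexene made by the cycloaddition itself, all six carbons coming from diene and dienophile, and ring A closes as the six-membered tether ring in which C1–C4 link C10 to C5. The tether forces silyloxy and formyl into a 1,3 relation, so the donor raises the diene HOMO but does not polarise it toward C5; neutral heating is therefore chosen over a Lewis acid, which would favour Mukaiyama-type attack of C7 on a complexed aldehyde. The C5/C10 relation comes from the fold with formyl and C5 methyl endo and the tether exo, which gives 10α-H anti to the 5β-methyl (trans fusion). The diene face is chosen by C3 and C4: in the chair-like tether both the silyloxy and the methyl group are equatorial, whereas the other face would make both axial and put the C3 silyloxy group 1,3-diaxial to the C5 methyl. C6 follows from the E geometry and suprafacial addition (formyl cis to the C5 methyl, 6β); it is removed in step 12, so its configuration does not matter. The selectivities needed are endo over exo and one π-face over the other, secured by the E-enal, the formyl group and the two equatorial tether substituents.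

Step 11
Reactants: 15 8-(tert-butyldimethylsilyloxy)-6β-formyl-4β,5β-dimethyl-3α-(triethylsilyloxy)-trans-octal-8-ene
Product: 17 9α-(tert-butyldimethylsilyloxy)-6β-formyl-4β,5β-dimethyl-3α-(triethylsilyloxy)-trans-decalin-8-one, via silyloxy epoxide 16 (not isolated)
Conditions: mCPBA (1.05 equiv), NaHCO3, CH2Cl2, −20 → 0 °C
Reagents that add atoms: mCPBA, OOC(=O)c1cccc(Cl)c1
Why: Rubottom oxidation; the peracid attacks the C8=C9 enol silane from the α face, away from the axial C5 methyl, and epoxide 16 opens with 1,4-silyl shift to the α-silyloxy ketone with the equatorial 9α-oxygen; the enol silane reacts far faster than the aldehyde.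

Step 12
Reactants: 17 9α-(tert-butyldimethylsilyloxy)-6β-formyl-4β,5β-dimethyl-3α-(triethylsilyloxy)-trans-decalin-8-one
Product: 18 9α-(tert-butyldimethylsilyloxy)-4β,5β-dimethyl-3α-(triethylsilyloxy)-trans-decalin-8-one
Conditions: RhCl(PPh3)3 (1.2 equiv), PhCN, 130 °C
Reagents that add atoms: none
Why: Tsuji–Wilkinson decarbonylation; oxidative addition of the formyl C–H to monovalent rhodium, CO extrusion and C–H reductive elimination turn C6 into CH2 under neutral conditions, and no alkene is present that could isomerise.

Step 13
Reactants: 18 9α-(tert-butyldimethylsilyloxy)-4β,5β-dimethyl-3α-(triethylsilyloxy)-trans-decalin-8-one; 19 acetone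
Product: 22 9α-(tert-butyldimethylsilyloxy)-7α-(2-hydroxypropan-2-yl)-4β,5β-dimethyl-3α-(triethylsilyloxy)-trans-decalin-8-one, via lithium enolate 20 (not isolated), via chlorozinc enolate 21 (not isolated)
Conditions: LiN(i-Pr)2, THF, −78 °C; ZnCl2, −78 °C; 19, −78 → −40 °C; aq. NH4Cl
Reagents that add atoms: none
Why: Kinetic deprotonation occurs at the C7 methylene and not at the hindered silyloxy-bearing C9; the zinc enolate adds to acetone from the α face, opposite the axial C5 methyl, to give the equatorial 7α side chain, which is also the thermodynamic outcome of this reversible aldol addition.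

Step 14
Reactants: 22 9α-(tert-butyldimethylsilyloxy)-7α-(2-hydroxypropan-2-yl)-4β,5β-dimethyl-3α-(triethylsilyloxy)-trans-decalin-8-one
Product: 24 9α-(tert-butyldimethylsilyloxy)-3α-(triethylsilyloxy)-trans-eremophil-11-en-8-one (7α-isopropenyl), via chlorosulfite ester 23 (not isolated)
Conditions: SOCl2, pyridine, CH2Cl2, −20 → 0 °C
Reagents that add atoms: none
Why: Dehydration of a tertiary carbinol through its chlorosulfite with pyridine as base; the six methyl hydrogens are accessible while the single ring hydrogen at C7 is axial beneath the C5 methyl, so elimination should give the isopropenyl group and leave C7 untouched.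

Step 15
Reactants: 24 9α-(tert-butyldimethylsilyloxy)-3α-(triethylsilyloxy)-trans-eremophil-11-en-8-one
Product: 25 9α-(tert-butyldimethylsilyloxy)-3α-hydroxy-trans-eremophil-11-en-8-one
Conditions: HF·pyridine, pyridine, THF, 0 °C
Reagents that add atoms: none
Why: Buffered fluoride cleaves the secondary triethylsilyl ether much faster than the hindered tert-butyldimethylsilyl ether beside the ketone, and the medium is not basic enough to move the C11 double bond into conjugation.

Step 16
Reactants: 25 9α-(tert-butyldimethylsilyloxy)-3α-hydroxy-trans-eremophil-11-en-8-one; 26 tigloyl chloride, (E)-2-methylbut-2-enoyl chloride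
Product: 27 9α-(tert-butyldimethylsilyloxy)-3α-tigloyloxy-trans-eremophil-11-en-8-one
Conditions: pyridine, DMAP (cat.), CH2Cl2, 0 °C → rt
Reagents that add atoms: none
Why: Acylation of the equatorial C3 alcohol with an acid chloride under nucleophilic catalysis; the E geometry of the tigloyl group is the stable one and is retained.

Step 17
Reactants: 27 9α-(tert-butyldimethylsilyloxy)-3α-tigloyloxy-trans-eremophil-11-en-8-one
Product: 28 9α-hydroxy-3α-tigloyloxy-trans-eremophil-11-en-8-one
Conditions: aq. HF (48 %), MeCN, 0 °C → rt
Reagents that add atoms: none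
Why: Acidic fluoride desilylation frees the C9 hydroxyl without base, so the α-ketol, the C7 stereocentre, the C11 alkene and the tiglate should not be disturbed.

Step 18
Reactants: 28 9α-hydroxy-3α-tigloyloxy-trans-eremophil-11-en-8-one; 29 senecioic acid, 3-methylbut-2-enoic acid
Product: 30 3α-tigloyloxy-9α-senecioyloxy-trans-eremophil-11-en-8-one, (3R,4R,5R,7S,9S,10R)
Conditions: DCC, DMAP (cat.), CH2Cl2, 0 °C → rt
Reagents that add atoms: none
Why: Steglich esterification with the free acid avoids the amine-induced vinylketene path that deconjugates senecioyl donors; the equatorial 9α-hydroxyl is acylated with retention and gives 30.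

## Compound list

1 | (S)-4-benzyl-3-propionyloxazolidin-2-one | CCC(=O)N1[C@@H](Cc2ccccc2)COC1=O | starting material
2 | 4-pentenal | C=CCCC=O | starting material
3 | Z-dibutylboron enolate of 1 | C/C=C(\OB(CCCC)CCCC)N1[C@@H](Cc2ccccc2)COC1=O | intermediate (not isolated)
4 | (S)-4-benzyl-3-[(2S,3R)-3-hydroxy-2-methylhept-6-enoyl]oxazolidin-2-one | C=CCC[C@@H](O)[C@H](C)C(=O)N1[C@@H](Cc2ccccc2)COC1=O | intermediate
5 | (2S,3R)-3-hydroxy-N-methoxy-N,2-dimethylhept-6-enamide | C=CCC[C@@H](O)[C@H](C)C(=O)N(C)OC | intermediate
6 | (2S,3R)-N-methoxy-N,2-dimethyl-3-(triethylsilyloxy)hept-6-enamide | C=CCC[C@@H](O[Si](CC)(CC)CC)[C@H](C)C(=O)N(C)OC | intermediate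
7 | (3S,4R)-3-methyl-4-(triethylsilyloxy)oct-7-en-2-one | C=CCC[C@@H](O[Si](CC)(CC)CC)[C@H](C)C(C)=O | intermediate
8 | triethyl phosphonoacetate | CCOC(=O)CP(=O)(OCC)OCC | starting material
9 | ethyl (2E,4R,5R)-3,4-dimethyl-5-(triethylsilyloxy)nona-2,8-dienoate | C=CCC[C@@H](O[Si](CC)(CC)CC)[C@H](C)/C(C)=C/C(=O)OCC | intermediate
10 | methyl vinyl ketone | C=CC(C)=O | starting material
11 | ethyl (2E,4R,5R,8E)-3,4-dimethyl-10-oxo-5-(triethylsilyloxy)undeca-2,8-dienoate | CC(=O)/C=C/CC[C@@H](O[Si](CC)(CC)CC)[C@H](C)/C(C)=C/C(=O)OCC | intermediate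
12 | ethyl (2E,4R,5R,8E)-10-(tert-butyldimethylsilyloxy)-3,4-dimethyl-5-(triethylsilyloxy)undeca-2,8,10-trienoate | C=C(O[Si](C)(C)C(C)(C)C)/C=C/CC[C@@H](O[Si](CC)(CC)CC)[C@H](C)/C(C)=C/C(=O)OCC | intermediate
13 | (2E,4R,5R,8E)-10-(tert-butyldimethylsilyloxy)-3,4-dimethyl-5-(triethylsilyloxy)undeca-2,8,10-trien-1-ol | C=C(O[Si](C)(C)C(C)(C)C)/C=C/CC[C@@H](O[Si](CC)(CC)CC)[C@H](C)/C(C)=C/CO | intermediate
14 | (2E,4R,5R,8E)-10-(tert-butyldimethylsilyloxy)-3,4-dimethyl-5-(triethylsilyloxy)undeca-2,8,10-trienal | C=C(O[Si](C)(C)C(C)(C)C)/C=C/CC[C@@H](O[Si](CC)(CC)CC)[C@H](C)/C(C)=C/C=O | intermediate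
15 | 8-(tert-butyldimethylsilyloxy)-6β-formyl-4β,5β-dimethyl-3α-(triethylsilyloxy)-trans-octal-8-ene | C1[C@@H](C=O)[C@]2(C)[C@@H](C)[C@H](O[Si](CC)(CC)CC)CC[C@H]2C=C1O[Si](C)(C)C(C)(C)C | intermediate
16 | 8α,9α-epoxy-8β-(tert-butyldimethylsilyloxy)-6β-formyl-4β,5β-dimethyl-3α-(triethylsilyloxy)-trans-decalin | C1[C@@H](C=O)[C@]2(C)[C@@H](C)[C@H](O[Si](CC)(CC)CC)CC[C@H]2[C@@H]3O[C@]13O[Si](C)(C)C(C)(C)C | intermediate (not isolated)
17 | 9α-(tert-butyldimethylsilyloxy)-6β-formyl-4β,5β-dimethyl-3α-(triethylsilyloxy)-trans-decalin-8-one | C1[C@@H](C=O)[C@]2(C)[C@@H](C)[C@H](O[Si](CC)(CC)CC)CC[C@H]2[C@H](O[Si](C)(C)C(C)(C)C)C1=O | intermediate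
18 | 9α-(tert-butyldimethylsilyloxy)-4β,5β-dimethyl-3α-(triethylsilyloxy)-trans-decalin-8-one | C1C[C@]2(C)[C@@H](C)[C@H](O[Si](CC)(CC)CC)CC[C@H]2[C@H](O[Si](C)(C)C(C)(C)C)C1=O | intermediate
19 | acetone | CC(C)=O | starting material
20 | lithium C7=C8 enolate of 18 | [Li]OC1=CC[C@]2(C)[C@@H](C)[C@H](O[Si](CC)(CC)CC)CC[C@H]2[C@@H]1O[Si](C)(C)C(C)(C)C | intermediate (not isolated)
21 | chlorozinc C7=C8 enolate of 18 | Cl[Zn]OC1=CC[C@]2(C)[C@@H](C)[C@H](O[Si](CC)(CC)CC)CC[C@H]2[C@@H]1O[Si](C)(C)C(C)(C)C | intermediate (not isolated)
22 | 9α-(tert-butyldimethylsilyloxy)-7α-(2-hydroxypropan-2-yl)-4β,5β-dimethyl-3α-(triethylsilyloxy)-trans-decalin-8-one | CC(C)(O)[C@@H]1C[C@]2(C)[C@@H](C)[C@H](O[Si](CC)(CC)CC)CC[C@H]2[C@H](O[Si](C)(C)C(C)(C)C)C1=O | intermediate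
23 | chlorosulfite ester of 22 | CC(C)(OS(=O)Cl)[C@@H]1C[C@]2(C)[C@@H](C)[C@H](O[Si](CC)(CC)CC)CC[C@H]2[C@H](O[Si](C)(C)C(C)(C)C)C1=O | intermediate (not isolated)
24 | 9α-(tert-butyldimethylsilyloxy)-3α-(triethylsilyloxy)-trans-eremophil-11-en-8-one | C=C(C)[C@@H]1C[C@]2(C)[C@@H](C)[C@H](O[Si](CC)(CC)CC)CC[C@H]2[C@H](O[Si](C)(C)C(C)(C)C)C1=O | intermediate
25 | 9α-(tert-butyldimethylsilyloxy)-3α-hydroxy-trans-eremophil-11-en-8-one | C=C(C)[C@@H]1C[C@]2(C)[C@@H](C)[C@H](O)CC[C@H]2[C@H](O[Si](C)(C)C(C)(C)C)C1=O | intermediate
26 | tigloyl chloride, (E)-2-methylbut-2-enoyl chloride | C/C=C(\C)C(=O)Cl | starting material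
27 | 9α-(tert-butyldimethylsilyloxy)-3α-tigloyloxy-trans-eremophil-11-en-8-one | C=C(C)[C@@H]1C[C@]2(C)[C@@H](C)[C@H](OC(=O)/C(C)=C/C)CC[C@H]2[C@H](O[Si](C)(C)C(C)(C)C)C1=O | intermediate
28 | 9α-hydroxy-3α-tigloyloxy-trans-eremophil-11-en-8-one | C=C(C)[C@@H]1C[C@]2(C)[C@@H](C)[C@H](OC(=O)/C(C)=C/C)CC[C@H]2[C@H](O)C1=O | intermediate
29 | senecioic acid, 3-methylbut-2-enoic acid | CC(C)=CC(=O)O | starting material
30 | 3α-tigloyloxy-9α-senecioyloxy-trans-eremophil-11-en-8-one (CNP0375730.3) | C=C(C)[C@@H]1C[C@]2(C)[C@@H](C)[C@H](OC(=O)/C(C)=C/C)CC[C@H]2[C@H](OC(=O)C=C(C)C)C1=O | target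

## Step count and least certain steps

Total step count: 18. Longest linear sequence: 18 steps (1 and 2 to 30). The route is fully linear; 8, 10, 19, 26 and 29 enter as purchased.

**Step 10 (key step).** The tether holds silyloxy and formyl 1,3, so the donor does not lower the barrier as it does in an unconstrained pairing. The cyclisation may therefore need a temperature at which the endo preference of the formyl group is small, giving erosion of the trans fusion. E/Z drift of the β‑methyl enal and acid‑induced loss of the enol silane are further risks at that temperature. The fallback gives up the silyloxy group on the diene so that a Lewis acid can be used. It sets out from 9 and returns at 17.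
- Cross‑metathesis with crotonaldehyde should give ethyl (2E,4R,5R,8E)-3,4-dimethyl-10-oxo-5-(triethylsilyloxy)deca-2,8-dienoate F1.
- Wittig methylenation (Ph3P=CH2) should give ethyl (2E,4R,5R,8E)-3,4-dimethyl-5-(triethylsilyloxy)undeca-2,8,10-trienoate F2.
- i-Bu2AlH should give (2E,4R,5R,8E)-3,4-dimethyl-5-(triethylsilyloxy)undeca-2,8,10-trien-1-ol F3, and MnO2 should give (2E,4R,5R,8E)-3,4-dimethyl-5-(triethylsilyloxy)undeca-2,8,10-trienal F4.
- Me2AlCl in CH2Cl2 at −78 to −20 °C, the textbook endo‑selective variant, should close 6β-formyl-4β,5β-dimethyl-3α-(triethylsilyloxy)-trans-octal-8-ene F5.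
- OsO4 with N‑methylmorpholine N‑oxide should add to C8=C9 from the α face to give 6β-formyl-8α,9α-dihydroxy-4β,5β-dimethyl-3α-(triethylsilyloxy)-trans-decalin F6.
- Selective oxidation of the axial, less hindered 8α‑hydroxyl (Bu2SnO, then N‑bromosuccinimide) should give 6β-formyl-9α-hydroxy-4β,5β-dimethyl-3α-(triethylsilyloxy)-trans-decalin-8-one F7.
- TBSOTf with 2,6‑lutidine leads back to 17.

The price is three more steps and a regioselective diol oxidation.

**Step 14.** Elimination may run toward the ring and give the conjugated isopropylidene ketone, or chloride may substitute at the tertiary centre. Any base strong enough to correct this would also move the double bond. The fallback sets out from 18 and returns at 24, replacing steps 13 and 14. It is a palladium‑catalysed α‑alkenylation of the ketone enolate with 2‑bromopropene (Pd2(dba)3 as a source of zerovalent palladium, P(t-Bu)3, LiN(SiMe3)2, toluene). This is a known ketone α‑vinylation that transfers the isopropenyl group intact and should deliver it from the α face. It makes no new compound (F0).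

**Step 12.** Oxidative addition at a formyl group beside a quaternary carbon may be slow. β‑Hydride loss from the alkyl rhodium hydride toward C7 would then compete and give an alkene, and prolonged heating may epimerise C9. The fallback sets out from 17 and returns at 18. Pinnick oxidation (NaClO2, NaH2PO4, 2‑methyl‑2‑butene) should give 9α-(tert-butyldimethylsilyloxy)-4β,5β-dimethyl-8-oxo-3α-(triethylsilyloxy)-trans-decalin-6β-carboxylic acid F8. Coupling with N‑hydroxypyridine‑2‑thione (DCC) should give its 2-thioxopyridin-1(2H)-yl ester F9. Barton decarboxylation with t‑BuSH under visible light then gives 18.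

**Step 5.** The olefination may give too much Z isomer, which would lead to the cis fusion in step 10. The basic medium may also enolise the ketone and scramble C4, or eliminate the silyloxy group. The fallback sets out from 6 and returns at 9. i-Bu2AlH should give (2S,3R)-2-methyl-3-(triethylsilyloxy)hept-6-enal F10. Ohira–Bestmann homologation (dimethyl (1-diazo-2-oxopropyl)phosphonate, K2CO3, MeOH) should give (3R,4R)-3-methyl-4-(triethylsilyloxy)oct-7-en-1-yne F11. Negishi carboalumination (AlMe3, Cp2ZrCl2 cat.) with an ethyl chloroformate quench adds methyl and the ester syn across the alkyne and should give 9 as the E isomer only.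

## Further compounds

F1 | step 10 | ethyl (2E,4R,5R,8E)-3,4-dimethyl-10-oxo-5-(triethylsilyloxy)deca-2,8-dienoate | O=C/C=C/CC[C@@H](O[Si](CC)(CC)CC)[C@H](C)/C(C)=C/C(=O)OCC
F2 | step 10 | ethyl (2E,4R,5R,8E)-3,4-dimethyl-5-(triethylsilyloxy)undeca-2,8,10-trienoate | C=C/C=C/CC[C@@H](O[Si](CC)(CC)CC)[C@H](C)/C(C)=C/C(=O)OCC
F3 | step 10 | (2E,4R,5R,8E)-3,4-dimethyl-5-(triethylsilyloxy)undeca-2,8,10-trien-1-ol | C=C/C=C/CC[C@@H](O[Si](CC)(CC)CC)[C@H](C)/C(C)=C/CO
F4 | step 10 | (2E,4R,5R,8E)-3,4-dimethyl-5-(triethylsilyloxy)undeca-2,8,10-trienal | C=C/C=C/CC[C@@H](O[Si](CC)(CC)CC)[C@H](C)/C(C)=C/C=O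
F5 | step 10 | 6β-formyl-4β,5β-dimethyl-3α-(triethylsilyloxy)-trans-octal-8-ene | C1[C@@H](C=O)[C@]2(C)[C@@H](C)[C@H](O[Si](CC)(CC)CC)CC[C@H]2C=C1
F6 | step 10 | 6β-formyl-8α,9α-dihydroxy-4β,5β-dimethyl-3α-(triethylsilyloxy)-trans-decalin | C1[C@@H](C=O)[C@]2(C)[C@@H](C)[C@H](O[Si](CC)(CC)CC)CC[C@H]2[C@H](O)[C@@H]1O
F7 | step 10 | 6β-formyl-9α-hydroxy-4β,5β-dimethyl-3α-(triethylsilyloxy)-trans-decalin-8-one | C1[C@@H](C=O)[C@]2(C)[C@@H](C)[C@H](O[Si](CC)(CC)CC)CC[C@H]2[C@H](O)C1=O
F0 | step 14 | none | none
F8 | step 12 | 9α-(tert-butyldimethylsilyloxy)-4β,5β-dimethyl-8-oxo-3α-(triethylsilyloxy)-trans-decalin-6β-carboxylic acid | C1[C@@H](C(=O)O)[C@]2(C)[C@@H](C)[C@H](O[Si](CC)(CC)CC)CC[C@H]2[C@H](O[Si](C)(C)C(C)(C)C)C1=O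
F9 | step 12 | 2-thioxopyridin-1(2H)-yl ester of F8 | C1[C@@H](C(=O)ON3C=CC=CC3=S)[C@]2(C)[C@@H](C)[C@H](O[Si](CC)(CC)CC)CC[C@H]2[C@H](O[Si](C)(C)C(C)(C)C)C1=O
F10 | step 5 | (2S,3R)-2-methyl-3-(triethylsilyloxy)hept-6-enal | C=CCC[C@@H](O[Si](CC)(CC)CC)[C@H](C)C=O
F11 | step 5 | (3R,4R)-3-methyl-4-(triethylsilyloxy)oct-7-en-1-yne | C=CCC[C@@H](O[Si](CC)(CC)CC)[C@H](C)C#C
A1 | alternative 1 | cis-fused 9,9-dimethoxy-4,5-dimethyloctal-3-en-8-one | O=C1CC[C@]2(C)C(C)=CCC[C@@H]2C1(OC)OC
A2 | alternative 1 | 3,3-dimethoxy-5,6-dimethyl-2-vinylbicyclo[2.2.2]oct-5-en-2-ol (vinyl syn to the ring alkene) | C=C[C@@]1(O)[C@@H]2CC[C@@H](C(C)=C2C)C1(OC)OC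
A3 | alternative 2 | 3α-(tert-butyldimethylsilyloxy)-trans-eremophil-11-en-8β-ol | C=C(C)[C@@H]1C[C@]2(C)[C@@H](C)[C@H](O[Si](C)(C)C(C)(C)C)CC[C@H]2C[C@H]1O
A4 | alternative 2 | 3α-(tert-butyldimethylsilyloxy)-7,8-seco-eremophil-7(11)-en-8-al | CC(C)=CC[C@]1(C)[C@@H](C)[C@H](O[Si](C)(C)C(C)(C)C)CC[C@H]1CC=O
A5 | alternative 3 | 9α-hydroxy-4β,5β-dimethyl-trans-decalin-3,8-dione | C1C[C@]2(C)[C@@H](C)C(=O)CC[C@H]2[C@H](O)C1=O
A6 | alternative 3 | (5E,9Z)-9-(tert-butyldimethylsilyloxy)-5-methyl-2-oxoundeca-5,9-dienal | O=CC(=O)CC/C(C)=C/CC/C(O[Si](C)(C)C(C)(C)C)=C/C
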